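A small charge of starting material turns into intermediate, and two nucleophiles, both in excess of it, compete for that intermediate: the first gives target (idle adduct counted in), the second gives other capture product. The question in this oral is how much the order of addition matters.

| flask | starting material | first nucleophile | second nucleophile | remark | time |
|---|---|---|---|---|---|
| theta | 19 mM | 57 mM | 20.9 mM | run made earlier |  |
| zeta | 19 mM | 38 mM | 20.9 mM | run made earlier |  |
| beta | 19 mM | 86 mM | 20.9 mM | run made earlier |  |
| teal | 19 mM | 57.0 mM (fed, over 12 min) | 20.9 mM | all else is in the flask from the start; the feed brings no volume worth counting | 15 min |
| green | 19 mM (in portions, 3, over 12 min) | 57.0 mM | 20.9 mM | first portion at the start, last at 12 min | 15 min |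
| ochre | 19 mM | 57.0 mM | 20.9 mM | everything together at the start | 15 min |
| amber | 19 mM (fed, over 12 min) | 57.0 mM | 20.9 mM | all else is in the flask from the start; the feed brings no volume worth counting | 15 min |

- theta (time / min: target / %, other capture product / %): 1.33: 46.2, 54.7; 2.50: 47.6, 52.4; 4.00: 46.6, 51.2; 8.00: 46.5, 53.9; 15.0: 46.9, 53.7
- zeta (time / min: target / %, other capture product / %): 3.00: 37.9, 62.3; 6.00: 38.2, 64.1; 10.0: 36.4, 62.7; 12.0: 38.1, 62.7; 15.0: 36.7, 62.9
- beta (time / min: target / %, other capture product / %): 1.33: 57.2, 42.1; 4.00: 56.2, 43.8; 8.00: 55.8, 44.1; 10.0: 55.0, 43.3; 15.0: 55.0, 43.2

(readings scatter by 1 percentage point)

- what is said of target includes idle adduct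
- the analysis behind the earlier runs scatters by 1 percentage point, standard deviation
- reactions considered so far: starting material -> intermediate; first nucleophile + intermediate -> target; second nucleophile + intermediate -> other capture product; first nucleophile -> decomposed reagent; first nucleophile + target <-> idle adduct

- the flask that comes out highest in share of target in target plus other capture product, or "all alike" when all lie within 1.5 percentage points (teal / green / ochre / amber / all alike)
- share of target in target plus other capture product at the end, teal
- share of target in target plus other capture product at the end, green
- share of target in target plus other capture product at the end, ochre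
- share of target in target plus other capture product at the end, amber

What do the earlier runs hold? In theta the two products already sum to 101% at 1.33 min, and later readings wander within the scatter.

Which number do you take from them? Zeta gives 0.321 and beta 0.309, so I carry their mean, 0.315, as the capture weight: target over other capture product, divided by first over second nucleophile, each charge taken as a multiple of the starting material charge. It is an apparent selectivity factor for a flask charged at once.

Where is zero on that scale? A weight of 1 is the statistical case, capture in proportion to the charges, which would give ochre 73.2%. The readings put the first nucleophile at about a third of that.

So ochre? Its charges are 3.00 and 1.10, so target over other capture product is 0.860, a share of 46.2%. Theta, which did not enter the weight, reads 46.6%.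

And teal? Theta's products sum to the whole charge at its first reading, 1.33 min, which is merely where sampling began, and by then teal's feed has delivered 11.1% of its charge. Counting all of that as present, with none of the fed nucleophile decomposed, gives a ratio of 0.0953, a share of 8.70%; I hold this as a generous figure for teal, not as an estimate of it.

Now the weak spot: amber and green? The weight needs the first nucleophile as it stands when the intermediate appears, and these runs stop reporting on it after 1.33 min. I commit to ochre highest and leave both below it, unsized.

The forecast, which does size them, printed 5% for teal, 45.5% for green, 46.8% for ochre and 45.5% for amber, holding that "amber and green follow the same trajectory".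

The flasks give 2.89% for teal, 15.2% for green, 46.7% for ochre and 1.67% for amber, so ochre comes out highest.

    starting material → intermediate (k = 0.163 s⁻¹)
    first nucleophile + intermediate → target (k = 13.2 L mol⁻¹ s⁻¹)
    second nucleophile + intermediate → other capture product (k = 31.1 L mol⁻¹ s⁻¹)
    first nucleophile → decomposed reagent (k = 0.0504 s⁻¹)
    first nucleophile + target ⇌ idle adduct, settled at all times (K = 99.9 L mol⁻¹)

Turned around, the weight reads amber's share as a nucleophile ratio of 0.0539 met by the intermediate, hardly any of the 2.73 charged, and amber ends with 56.7 mM of decomposed reagent. The neighbour of ochre, charged with 140 mM of first nucleophile, 7.37 times the starting material, is again a flask charged at once. The same weight gives it a ratio of 2.11, a share of 67.9%. That flask gives 67.4%.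

The runs are calculated with constants of no real substance; noise was put on by code.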